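The runs were computed from invented constants; noise was put on by code.

Sunday's flask cannot have stalled for want of starting material, because at 8.00 h it still showed 56.7%, more than the 38.2% of target.

the same everywhere: starting material 36 mM; free catalyst 2.5 mol%

|  | coupling partner | second substrate | protic impurity | temperature | remark | time |
|---|---|---|---|---|---|---|
| Sunday's | 0.95 equiv | 5 equiv | 1.8 mM | 0 °C | the very flask that is asked about, followed so far |  |
| Saturday's | 0.95 equiv | 5 equiv | 1.8 mM | 6 °C | run made earlier |  |
| flask | 0.950 equiv | 5.00 equiv | 1.80 mM | 0 °C |  | 12 h |

| run | time / h | target / % | starting material / % |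
|---|---|---|---|
| Sunday's | 0.500 | 27.1 | 67.9 |
| Sunday's | 1.00 | 33.4 | 62.4 |
| Sunday's | 2.00 | 36.4 | 58.6 |
| Sunday's | 4.00 | 37.9 | 57.1 |
| Sunday's | 8.00 | 38.2 | 56.7 |
| Saturday's | 0.500 | 27.5 | 67.2 |
| Saturday's | 1.00 | 31.4 | 64.2 |
| Saturday's | 2.00 | 32.5 | 62.4 |
| Saturday's | 4.00 | 32.7 | 62.6 |
| Saturday's | 8.00 | 32.3 | 62.8 |

(scatter of a reading: 0.3 percentage points)

- target taken out counts as made
- additions bring no volume worth counting

- noon: at 12 h add coupling partner, 50.0% of the amount charged, then wait 6.0 h
- winter: at 12 h add free catalyst, 100% of the amount charged, then wait 6.0 h
- spring: at 12 h take out 90% of the target then present, then wait 6.0 h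
- midnight: change nothing and wait 6.0 h more
- dawn: at 12 h raise the temperature by 25 K, then wait 6.0 h

1. target, in percent of the starting material first charged, at 12 h
2. the remedy with the largest gain of target, or "none" below 2 percentage points (noon / winter / spring / midnight / dawn / none)
3. target present, with what was taken out counted in, in percent of the starting material first charged, after spring
4. target present, with what was taken out counted in, in percent of the starting material first charged, after midnight

I went through Sunday's run in slow motion, following one molecule of starting material. In the first instants, before 0.500 h, the balance of target and starting material fell short by 5.00%, and the protic impurity amounted to 5.00% of the starting material, so I read the first fork as a quench that was over early and took a fixed share. In the middle the target rose 6.3 percentage points in half an hour, then 3 points in the next hour. At the end, from 4.00 h to 8.00 h, it rose 0.3 points, about the scatter of 0.3 points.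

The second fork lay between conversion and whatever ended conversion, and the readings did not tell me whether that was the catalyst's death or a loss of coupling partner, which the second substrate might also take. A molecule that escaped the quench stayed unconverted with chance exp(−reach), and I took the reach, the pseudo-first-order rate constant summed over the run up to the stall, as the logarithm of starting material past the quench over starting material at the stall: 0.516 on Sunday. Saturday's flask began alike but reached 0.414, less at 6 °C, which fitted a catalyst dying sooner when warmer. I assumed that, at fixed loading and temperature, the reach scales with the coupling partner in hand when the catalyst starts. I committed to about 38.2% at 12 h, and I chose fresh catalyst as the remedy.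

The forecast gave 38.3%, with 38.4% after spring and 38.4% after midnight, and chose winter, expecting about 15 points, on the ground that catalyst death, “faster when warmer, explains both the stall and the curvature”.

The flask gave 38.0% at 12 h, and the best remedy was winter.

    second substrate + coupling partner + free catalyst → free catalyst + second product (k = 4.90 M⁻² s⁻¹, Ea = 39.0 kJ mol⁻¹)
    starting material + protic impurity → quenched substrate (k = 0.270 M⁻¹ s⁻¹, Ea = 39.0 kJ mol⁻¹)
    starting material + coupling partner + free catalyst → free catalyst + target (k = 14.0 M⁻² s⁻¹, Ea = 35.0 kJ mol⁻¹)
    free catalyst → spent catalyst (k = 3.00 × 10⁻⁴ s⁻¹, Ea = 88.0 kJ mol⁻¹)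
    2 second substrate → self-condensation product (k = 0.00270 M⁻¹ s⁻¹, Ea = 47.0 kJ mol⁻¹)
    (constants at 0 °C)

At 12 h the flask held 0% of its free catalyst and 13.9% of its coupling partner. The reach scaled to that partner promised a fresh charge 3.9 points, above the 2 points mark, and winter gave 7.1 points, more than that.

On a second flask, the same but with 1.60 equiv of coupling partner, the scaled reach of 0.869 gives 55.2% target. The computed flask gave 57.3%.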